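**Retrosynthetic overview**
1. Sigmoidin D comes from its tri-O-benzyl ether 17 by a final global hydrogenolysis.
2. Key disconnection: the C2–aryl bond of ring C, made by rhodium-catalysed enantioselective 1,4-addition of arylboronic acid 12 to the preformed chromone 16. This sets C2 directly and replaces the usual chalcone aldol/cyclisation.
3. Boronic acid 12 comes from bromochromanol 9, whose carbinol centre is set by Jacobsen–Katsuki epoxidation of chromene 7 and benzylic hydride opening.
4. Chromene 7 (ring D fused to ring B) comes from 2-(benzyloxy)phenol by bromination, propargylation and a propargyl Claisen cascade; chromone 16 (ring C fused to ring A) comes from 2,4,6-trihydroxyacetophenone through an enaminone.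
5. Ring order: ring D on ring B, then ring C on ring A, then union of the two halves at C2, then deprotection.

Assumption: (S)-MeO-F12-BIPHEP is taken to give the (2S)-adduct, the same facial sense in which (S)-biaryl bisphosphine rhodium catalysts give (S)-3-arylcyclohexanones; if the first run shows the reverse, the (R)-ligand is used.

**Step 1**
Reactants: 1 2-(benzyloxy)phenol
Product: 2 2-(benzyloxy)-4-bromophenol
Conditions: NBS (1.0 equiv), MeCN, 0 °C to rt
Reagents that add atoms: N-bromosuccinimide, O=C1CCC(=O)N1Br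
Why: Electrophilic aromatic bromination, in which the free hydroxyl is the stronger director and its para position is open, so bromine enters C4 as it does with guaiacol.

**Step 2**
Reactants: 2 2-(benzyloxy)-4-bromophenol; 3 3-chloro-3-methylbut-1-yne
Product: 4 2-(benzyloxy)-4-bromo-1-[(2-methylbut-3-yn-2-yl)oxy]benzene
Conditions: K2CO3, KI, CuI (cat.), acetone, 56 °C
Reagents that add atoms: none
Why: Copper-assisted Williamson-type O-propargylation of the phenoxide by the tertiary propargylic chloride, the standard entry to aryl 1,1-dimethylpropargyl ethers.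

**Step 3**
Reactants: 4 2-(benzyloxy)-4-bromo-1-[(2-methylbut-3-yn-2-yl)oxy]benzene
Product: 7 8-(benzyloxy)-6-bromo-2,2-dimethyl-2H-chromene, via allenylphenol 5 (not isolated), via quinone methide 6 (not isolated)
Conditions: PhNEt2, 185 °C
Reagents that add atoms: none
Why: Aromatic propargyl Claisen rearrangement into the only free ortho position, followed by 1,5-hydrogen shift and oxa-6π electrocyclisation, is the classical cascade to 2,2-dimethyl-2H-chromenes and closes ring D.

**Step 4**
Reactants: 7 8-(benzyloxy)-6-bromo-2,2-dimethyl-2H-chromene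
Product: 8 (3S,4S)-8-(benzyloxy)-6-bromo-3,4-epoxy-2,2-dimethylchromane
Conditions: (S,S)-Mn(salen)Cl (4 mol %; salen = N,N'-bis(3,5-di-tert-butylsalicylidene)cyclohexane-1,2-diamine dianion), 4-phenylpyridine N-oxide (20 mol %), aq NaOCl (pH 11.3, Na2HPO4), CH2Cl2, 0 °C
Reagents that add atoms: sodium hypochlorite, [Na+].[O-]Cl
Why: Jacobsen–Katsuki epoxidation, for which 2,2-dimethylchromenes are the best substrate class (typically above 95 % ee), and the (S,S)-catalyst delivers oxygen to the face that gives the (3S,4S)-epoxide, which fixes the future carbinol centre.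

**Step 5**
Reactants: 8 (3S,4S)-8-(benzyloxy)-6-bromo-3,4-epoxy-2,2-dimethylchromane
Product: 9 (3S)-8-(benzyloxy)-6-bromo-2,2-dimethylchroman-3-ol
Conditions: LiBHEt3 (1.5 equiv), THF, 0 °C; then H2O
Reagents that add atoms: none
Why: Regioselective SN2 hydride opening of the epoxide at the benzylic C4 (C3 is shielded by the quaternary C2, and nucleophiles open these epoxides at C4), so the C3–O bond is untouched and C3 stays (S).

**Step 6**
Reactants: 9 (3S)-8-(benzyloxy)-6-bromo-2,2-dimethylchroman-3-ol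
Product: 12 [(3S)-8-(benzyloxy)-3-hydroxy-2,2-dimethylchroman-6-yl]boronic acid, via dilithio species 10 (not isolated), via borate complex 11 (not isolated)
Conditions: n-BuLi (2.2 equiv), THF, −78 °C; B(OiPr)3 (3 equiv), −78 °C to rt; 1 M HCl
Reagents that add atoms: triisopropyl borate, CC(C)OB(OC(C)C)OC(C)C; water, O
Why: Deprotonation of the alcohol and bromine–lithium exchange give the aryllithium, which is trapped by the borate ester and hydrolysed on work-up (lithiation–borylation), without touching C3.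

**Step 7**
Reactants: 13 2,4,6-trihydroxyacetophenone
Product: 14 1-[2,4-bis(benzyloxy)-6-hydroxyphenyl]ethanone
Conditions: BnBr (2.1 equiv), K2CO3, DMF, rt
Reagents that add atoms: benzyl bromide, BrCc1ccccc1
Why: Williamson etherification in which the hydroxyl hydrogen-bonded to the ketone is the least nucleophilic and stays free when two equivalents of benzyl bromide are used.

**Step 8**
Reactants: 14 1-[2,4-bis(benzyloxy)-6-hydroxyphenyl]ethanone
Product: 16 5,7-bis(benzyloxy)-4H-chromen-4-one, via enaminone 15 (not isolated)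
Conditions: Me2NCH(OMe)2, 95 °C; then conc. HCl, CH2Cl2, 40 °C
Reagents that add atoms: N,N-dimethylformamide dimethyl acetal, COC(OC)N(C)C
Why: Condensation of the methyl ketone with the formamide acetal gives the enaminone, and acid triggers intramolecular oxa-Michael addition of the phenol with loss of dimethylamine (enaminone chromone synthesis), closing ring C.

**Step 9**
Reactants: 12 [(3S)-8-(benzyloxy)-3-hydroxy-2,2-dimethylchroman-6-yl]boronic acid; 16 5,7-bis(benzyloxy)-4H-chromen-4-one
Product: 17 (2S)-5,7-bis(benzyloxy)-2-[(3S)-8-(benzyloxy)-3-hydroxy-2,2-dimethyl-3,4-dihydro-2H-chromen-6-yl]-2,3-dihydro-4H-chromen-4-one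
Conditions: [Rh(OH)((S)-MeO-F12-BIPHEP)]2 (1.5 mol %; ligand = (S)-6,6'-dimethoxy-2,2'-bis[bis(3,4,5-trifluorophenyl)phosphino]-1,1'-biphenyl), 16 (1.3 equiv), CH2Cl2/H2O (20:1), 20 °C
Reagents that add atoms: none
Why: Rhodium-catalysed asymmetric 1,4-addition of an arylboronic acid to a chromone (Hayashi–Miyaura reaction), in which the aryl–rhodium species adds across C2=C3 on the face selected by the electron-poor (S)-bisphosphine to set C2 as (S), while fast protonation of the rhodium enolate in CH2Cl2/H2O suppresses ring opening and 1,2-addition and the remote carbinol centre is not involved.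

**Step 10**
Reactants: 17 (2S)-5,7-bis(benzyloxy)-2-[(3S)-8-(benzyloxy)-3-hydroxy-2,2-dimethyl-3,4-dihydro-2H-chromen-6-yl]-2,3-dihydro-4H-chromen-4-one
Product: 18 Sigmoidin D
Conditions: H2 (1 atm), 10 % Pd/C, EtOAc/MeOH (1:1), rt, stopped after uptake of 3 equiv H2
Reagents that add atoms: none
Why: Catalytic hydrogenolysis cleaves the three benzyl ethers under neutral conditions that leave the aryl ketone, the flavanone C2–O bond and both stereocentres intact, as is routine for benzyl-protected flavanones.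

**Compound list**
1 | 2-(benzyloxy)phenol | Oc1ccccc1OCc1ccccc1 | starting material
2 | 2-(benzyloxy)-4-bromophenol | Oc1ccc(Br)cc1OCc1ccccc1 | intermediate
3 | 3-chloro-3-methylbut-1-yne | C#CC(C)(C)Cl | starting material
4 | 2-(benzyloxy)-4-bromo-1-[(2-methylbut-3-yn-2-yl)oxy]benzene | C#CC(C)(C)Oc1ccc(Br)cc1OCc1ccccc1 | intermediate
5 | 2-(benzyloxy)-4-bromo-6-(3-methylbuta-1,2-dien-1-yl)phenol (allenylphenol) | CC(C)=C=Cc1cc(Br)cc(OCc2ccccc2)c1O | intermediate (not isolated)
6 | (6Z)-2-(benzyloxy)-4-bromo-6-(3-methylbut-2-en-1-ylidene)cyclohexa-2,4-dien-1-one (o-quinone methide) | CC(C)=C/C=C1/C=C(Br)C=C(OCc2ccccc2)C1=O | intermediate (not isolated)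
7 | 8-(benzyloxy)-6-bromo-2,2-dimethyl-2H-chromene | CC1(C)C=Cc2cc(Br)cc(OCc3ccccc3)c2O1 | intermediate
8 | (3S,4S)-8-(benzyloxy)-6-bromo-3,4-epoxy-2,2-dimethylchromane | CC1(C)Oc2c(OCc3ccccc3)cc(Br)cc2[C@@H]4O[C@@H]41 | intermediate
9 | (3S)-8-(benzyloxy)-6-bromo-2,2-dimethylchroman-3-ol | CC1(C)Oc2c(OCc3ccccc3)cc(Br)cc2C[C@@H]1O | intermediate
10 | lithium (3S)-8-(benzyloxy)-6-lithio-2,2-dimethylchroman-3-olate (dilithio species) | CC1(C)Oc2c(OCc3ccccc3)cc([Li])cc2C[C@@H]1O[Li] | intermediate (not isolated)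
11 | dilithium [(3S)-8-(benzyloxy)-2,2-dimethyl-3-oxidochroman-6-yl]tri(propan-2-yloxy)borate (borate complex) | CC1(C)Oc2c(OCc3ccccc3)cc([B-](OC(C)C)(OC(C)C)OC(C)C)cc2C[C@@H]1[O-].[Li+].[Li+] | intermediate (not isolated)
12 | [(3S)-8-(benzyloxy)-3-hydroxy-2,2-dimethylchroman-6-yl]boronic acid | CC1(C)Oc2c(OCc3ccccc3)cc(B(O)O)cc2C[C@@H]1O | intermediate
13 | 2,4,6-trihydroxyacetophenone | CC(=O)c1c(O)cc(O)cc1O | starting material
14 | 1-[2,4-bis(benzyloxy)-6-hydroxyphenyl]ethanone | CC(=O)c1c(O)cc(OCc2ccccc2)cc1OCc1ccccc1 | intermediate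
15 | (E)-1-[2,4-bis(benzyloxy)-6-hydroxyphenyl]-3-(dimethylamino)prop-2-en-1-one (enaminone) | CN(C)/C=C/C(=O)c1c(O)cc(OCc2ccccc2)cc1OCc1ccccc1 | intermediate (not isolated)
16 | 5,7-bis(benzyloxy)-4H-chromen-4-one | O=c1ccoc2cc(OCc3ccccc3)cc(OCc3ccccc3)c12 | intermediate
17 | (2S)-5,7-bis(benzyloxy)-2-[(3S)-8-(benzyloxy)-3-hydroxy-2,2-dimethyl-3,4-dihydro-2H-chromen-6-yl]-2,3-dihydro-4H-chromen-4-one | CC1(C)Oc2c(OCc3ccccc3)cc([C@@H]3CC(=O)c4c(OCc5ccccc5)cc(OCc5ccccc5)cc4O3)cc2C[C@@H]1O | intermediate
18 | Sigmoidin D, (2S)-5,7-dihydroxy-2-[(3S)-3,8-dihydroxy-2,2-dimethyl-3,4-dihydro-2H-chromen-6-yl]-2,3-dihydro-4H-chromen-4-one | CC1(C)Oc2c(O)cc([C@@H]3CC(=O)c4c(O)cc(O)cc4O3)cc2C[C@@H]1O | target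

**Step count and risks**
Total step count: 10. Longest linear sequence: 8 steps (steps 1 to 6, then 9 and 10); the chromone branch (steps 7 and 8) is convergent.

The three steps most likely to fail:

Step 9 (the key conjugate arylation). The 5,7-dialkoxychromone is a deactivated acceptor, the rhodium enolate can eliminate the ring oxygen to give a chalcone, and the electron-rich boronic acid can protodeboronate. The fallback sets out from bromide 9 and ketone 14 and comes back at 17. Bromide 9 is lithiated as in step 6 (n-BuLi 2.2 equiv, THF, −78 °C) but quenched with DMF to give (3S)-8-(benzyloxy)-3-hydroxy-2,2-dimethyl-3,4-dihydro-2H-chromene-6-carbaldehyde F1. Claisen–Schmidt condensation of this aldehyde with 14 (KOH, EtOH, rt) gives (E)-1-[2,4-bis(benzyloxy)-6-hydroxyphenyl]-3-[(3S)-8-(benzyloxy)-3-hydroxy-2,2-dimethyl-3,4-dihydro-2H-chromen-6-yl]prop-2-en-1-one F2. Intramolecular oxa-Michael addition (NaOAc, EtOH, 78 °C) then closes ring C to give 17 together with the (2R)-epimer of 17 F3. Because the carbinol centre is already fixed, the two are diastereomers, which are separated by preparative HPLC or crystallisation; the unwanted epimer is re-equilibrated through the chalcone under the same basic conditions, and the route resumes at 17.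

Step 4 (asymmetric epoxidation). The electron-rich 8-alkoxychromene oxide may hydrolyse or rearrange under the biphasic conditions, and the ee with an 8-substituent is untested. The fallback sets out from chromene 7 and comes back at 9, turning the epoxide's lability into the productive pathway. Chromene 7 is epoxidised without asymmetric control (mCPBA, NaHCO3, CH2Cl2, 0 °C) to racemic cis-8-(benzyloxy)-6-bromo-3,4-epoxy-2,2-dimethylchromane F4. Meinwald rearrangement (ZnI2 cat., toluene, rt; benzylic cation, 1,2-hydride shift) then gives 8-(benzyloxy)-6-bromo-2,2-dimethylchroman-3-one F5. The carbinol centre is set by Corey–Bakshi–Shibata reduction ((R)-2-methyl-CBS-oxazaborolidine 10 mol %, BH3·SMe2, THF, −20 °C); the quaternary C2 acts as the large group, so the (R)-catalyst gives (S)-alcohol 9.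

Step 6 (boronic acid through the dianion). Exchange may be incomplete, the benzyl ether may undergo Wittig rearrangement, and the product may protodeboronate on acidic work-up. The fallback sets out from 9 and comes back at 12. Miyaura borylation (PdCl2(dppf) 3 mol %, B2pin2, KOAc, dioxane, 90 °C), which tolerates the free alcohol, gives (3S)-8-(benzyloxy)-2,2-dimethyl-6-(4,4,5,5-tetramethyl-1,3,2-dioxaborolan-2-yl)chroman-3-ol F6. Oxidative removal of the pinacol (NaIO4, NH4OAc, acetone/H2O, rt) then gives boronic acid 12.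

**Further compounds**
F1 | step 9 | (3S)-8-(benzyloxy)-3-hydroxy-2,2-dimethyl-3,4-dihydro-2H-chromene-6-carbaldehyde | CC1(C)Oc2c(OCc3ccccc3)cc(C=O)cc2C[C@@H]1O
F2 | step 9 | (E)-1-[2,4-bis(benzyloxy)-6-hydroxyphenyl]-3-[(3S)-8-(benzyloxy)-3-hydroxy-2,2-dimethyl-3,4-dihydro-2H-chromen-6-yl]prop-2-en-1-one | CC1(C)Oc2c(OCc3ccccc3)cc(/C=C/C(=O)c3c(O)cc(OCc4ccccc4)cc3OCc3ccccc3)cc2C[C@@H]1O
F3 | step 9 | (2R)-5,7-bis(benzyloxy)-2-[(3S)-8-(benzyloxy)-3-hydroxy-2,2-dimethyl-3,4-dihydro-2H-chromen-6-yl]-2,3-dihydro-4H-chromen-4-one | CC1(C)Oc2c(OCc3ccccc3)cc([C@H]3CC(=O)c4c(OCc5ccccc5)cc(OCc5ccccc5)cc4O3)cc2C[C@@H]1O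
F4 | step 4 | racemic cis-8-(benzyloxy)-6-bromo-3,4-epoxy-2,2-dimethylchromane | CC1(C)Oc2c(OCc3ccccc3)cc(Br)cc2C4OC41
F5 | step 4 | 8-(benzyloxy)-6-bromo-2,2-dimethylchroman-3-one | CC1(C)Oc2c(OCc3ccccc3)cc(Br)cc2CC1=O
F6 | step 6 | (3S)-8-(benzyloxy)-2,2-dimethyl-6-(4,4,5,5-tetramethyl-1,3,2-dioxaborolan-2-yl)chroman-3-ol | CC1(C)Oc2c(OCc3ccccc3)cc(B3OC(C)(C)C(C)(C)O3)cc2C[C@@H]1O
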